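**Retrosynthetic overview**

1. Core numbering (bicyclo[2.2.2]oct-2-ene): C1 quaternary bridgehead (Me), C2 enol carbon, C3 hexenoyl-bearing carbon, C4 bridgehead CH, C5 C(Me)OH, C6 ketone, C7 CH–sorbyl, C8 CH–tetronate; ring A = C1–C6–C5–C4–C8–C7.
2. Last disconnection: the 3-methyltetronic acid, by Lacey–Dieckmann closure of an α-propionyloxy methyl ester on C8.
3. Key disconnection C3–C4: C3, the carbon between the C2 enol and the side-chain ketone, lies anti across C4–C5 to the tertiary C5 hydroxyl, which is the retron of an oxirane opened at C4; the C2=C3 enol is carried as an alkyne (ynone on C1) so that a phosphine makes C3 nucleophilic in the plane of the new bridge.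
4. Ring A comes from (R)-carvone: C1 is quaternised (Me, then ethynyl), a γ-selective copper bis(oxazoline) pyruvate aldol sets C8 and the tetronate carbinol, nucleophilic epoxidation gives the C4–C5 oxirane, and the isopropenyl group becomes the sorbyl ketone.
5. Ring order: ring A (from carvone), then the temporary C4–C5 oxirane, then both carbocyclic rings of the bicyclo[2.2.2]octene at once through the C3–C4 bond, then the tetronic acid.

Key step: step 11

Remark: the β-triketone is drawn as its C2 enol throughout, the monocyclic precursors keep the core numbers given above, and (E)-hex-4-enoic acid is taken as a catalogue compound.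

**Step 1**
Reactants: 1 (R)-(−)-carvone
Product: 2 trans-6-methylcarvone [(5R,6S)-2,6-dimethyl-5-(prop-1-en-2-yl)cyclohex-2-en-1-one]
Conditions: LiN(i-Pr)2 (LDA), THF, −78 °C, then MeI, −78 to 0 °C
Reagents that add atoms: iodomethane (CI)
Why: Kinetic deprotonation at C1 and SN2 methylation of the cross-conjugated lithium dienolate (enolate alkylation) should place the methyl group mainly trans to the C7 isopropenyl group; the configuration at C1 does not matter because C1 is enolised again in step 2.

**Step 2**
Reactants: 2 trans-6-methylcarvone
Product: 3 alkynyl ketone (6-ethynyl-6-methylcarvone; ethynyl on C1 trans to the C7 isopropenyl group)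
Conditions: LiN(i-Pr)2 (LDA), THF, −78 °C, then TMS-EBX, Bu4NF (TBAF), THF, −78 °C to rt
Reagents that add atoms: TMS-EBX, 1-[(trimethylsilyl)ethynyl]-1,2-benziodoxol-3(1H)-one (C[Si](C)(C)C#CI1OC(=O)c2ccccc12)
Why: Electrophilic α-alkynylation of the regenerated C1 enolate by the ethynyl benziodoxolone formed in the flask (conjugate addition to the trivalent iodine alkyne, loss of iodobenzoate, 1,2-shift of the alkylidene carbene) should create the quaternary C1 with the reagent approaching anti to the adjacent isopropenyl group, so that ethynyl and isopropenyl end up trans.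

**Step 3**
Reactants: 3 alkynyl ketone
Product: 4 linear trimethylsilyl dienol ether (C6=C5–C4=C8 diene with OSiMe3 on C6)
Conditions: Me3SiOTf, Et3N, CH2Cl2, 0 °C
Reagents that add atoms: trimethylsilyl triflate (C[Si](C)(C)OS(=O)(=O)C(F)(F)F)
Why: Soft enolisation with a silyl triflate and an amine: because C1 is quaternary the only removable hydrogens are those at C8, so the linear silyl dienol ether should form regiospecifically, and no stereocentre is made.

**Step 4**
Reactants: 4 linear trimethylsilyl dienol ether; 5 methyl pyruvate
Product: 7 γ-aldol adduct (methyl (S)-2-hydroxypropanoate unit on C8 trans to the C7 isopropenyl group), via silyl ether 6 (not isolated)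
Conditions: Cu(OTf)2/(S,S)-t-Bu-box (10 mol%), THF, −78 °C, then PPTS, MeOH, rt
Reagents that add atoms: none
Why: Catalytic enantioselective vinylogous Mukaiyama aldol addition to a copper-chelated pyruvate: the dienol ether should react at its γ-carbon C8 (the α-carbon C5 is fully substituted) on the ring face anti to the C7 isopropenyl group, while the (S,S)-ligand leaves the Si face of the ketone open and so sets the (S)-carbinol; acidic methanol then removes the transferred silyl group.

**Step 5**
Reactants: 7 γ-aldol adduct
Product: 8 propionate ester of 7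
Conditions: (EtCO)2O, DMAP, Et3N, CH2Cl2, 40 °C
Reagents that add atoms: propionic anhydride (CCC(=O)OC(=O)CC)
Why: DMAP-catalysed acylation of the tertiary alcohol (Steglich-type acyl transfer) touches no stereocentre; it brings in the three carbons of the later tetronic acid and blocks retro-aldol cleavage in the basic steps that follow.

**Step 6**
Reactants: 8 propionate ester
Product: 9 epoxy ketone (C4–C5 oxirane with its oxygen anti to the C8 side chain)
Conditions: t-BuOOH (in decane), DBU, CH2Cl2, 0 °C to rt
Reagents that add atoms: tert-butyl hydroperoxide (CC(C)(C)OO)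
Why: Weitz–Scheffer nucleophilic epoxidation: the tert-butyl peroxide anion should add to C4 anti to the bulky quaternary side chain on the neighbouring C8 and the enolate then closes the oxirane, which puts the C4–C5 oxygen on the ring face opposite to that side chain and to the C1 ethynyl group; the isolated alkene and the alkyne are inert to the nucleophilic oxidant.

**Step 7**
Reactants: 9 epoxy ketone
Product: 11 methyl ketone (acetyl on C7), via ozonide 10 (not isolated)
Conditions: O3, CH2Cl2, −78 °C (Sudan red end point), then Me2S, −78 °C to rt
Reagents that add atoms: ozone ([O-][O+]=O)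
Why: Ozonolysis with reductive work-up (Criegee mechanism) should cleave the only remaining alkene, which reacts far faster than the terminal alkyne, to the methyl ketone without affecting any stereocentre.

**Step 8**
Reactants: 11 methyl ketone; 12 (E)-crotonaldehyde
Product: 15 sorbyl ketone ((2E,4E)-hexa-2,4-dienoyl on C7), via lithium aldolate 13 (not isolated), via mesylate 14 (not isolated)
Conditions: LiN(SiMe3)2 (LiHMDS), THF, −78 °C, then 12, −78 °C, then MsCl, Et3N, −78 °C to rt
Reagents that add atoms: none
Why: One-pot aldol condensation: the kinetic lithium enolate of the methyl ketone (the oxiranyl ketone has no α-hydrogen) adds 1,2 to crotonaldehyde, and mesylation with E1cB elimination should give the conjugated dienone with the new alkene E on thermodynamic grounds, the transient carbinol centre being destroyed again.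

**Step 9**
Reactants: 16 (E)-hex-4-enoic acid
Product: 17 (E)-hex-4-enoyl chloride
Conditions: (COCl)2, DMF (cat.), CH2Cl2, 0 °C to rt
Reagents that add atoms: oxalyl chloride (O=C(Cl)C(=O)Cl)
Why: Standard conversion of the acid into its chloride through the chloroiminium (Vilsmeier-type) catalyst; no stereocentre is involved and the E alkene is untouched.

**Step 10**
Reactants: 15 sorbyl ketone; 17 (E)-hex-4-enoyl chloride
Product: 18 ynone ((E)-3-oxooct-6-en-1-yn-1-yl group on C1)
Conditions: PdCl2(PPh3)2 (2 mol%), CuI (4 mol%), Et3N, THF, rt
Reagents that add atoms: none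
Why: Acyl Sonogashira coupling of the terminal alkyne with the acid chloride under near-neutral conditions that the esters, the oxirane and the dienone should survive; no stereocentre is formed.

**Step 11**
Reactants: 18 ynone
Product: 20 bicyclic enol triketone (bicyclo[2.2.2]oct-2-ene with C2 enol and C5 carbinol), via phosphonium alkoxide 19 (not isolated)
Conditions: PMe3 (1.2 equiv.), t-BuOH/THF, rt to 40 °C, then H2O, rt
Reagents that add atoms: water (O)
Why: Proposed new method: trimethylphosphine adds reversibly to the β-carbon of the ynone (the alkyne carbon on C1) and the resulting β-phosphonio allenolate attacks the oxirane at C4 through the in-plane lobe of its α-carbon (C3), after which water adds to C2 of the vinylphosphonium enone and expels the phosphine to leave the C2 enol. The closest known reaction types are the phosphine-mediated intramolecular Morita–Baylis–Hillman alkylation of enones by tethered epoxides and the phosphine-catalysed addition of O–H nucleophiles to ynones; their combination on an ynone, with hydrolytic release of the phosphine, is new. The single C3–C4 bond closes both new six-membered rings of the bicyclo[2.2.2]octene, 6-exo-tet for ring C1–C2–C3–C4–C8–C7 and 6-endo-tet for ring C1–C2–C3–C4–C5–C6, through a boat of ring A. C4 is set by the tether, which reaches only the face of ring A that carries the ynone, and by SN2 inversion, so the new bond is anti to the C5 oxygen, whose configuration (fixed in step 6) is untouched. The step needs C- rather than O-alkylation and attack at C4 rather than C5: the zwitterion has its only oxygen on the remote side-chain carbonyl (closure through it would need an eight-membered ring), its reactive lobe lies in the plane of the forming C1–C2=C3–C4 bridge (a planar β-diketonate would be orthogonal to it and would close through oxygen), and C5 is fully substituted. Protonation of the zwitterion by the alcohol solvent is reversible, so the irreversible ring closure drains the equilibrium.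

**Step 12**
Reactants: 20 bicyclic enol triketone
Product: 21 target (CNP0539719.2)
Conditions: KOt-Bu (5 equiv.), THF/t-BuOH, 0 °C to rt, then aq. HCl
Reagents that add atoms: none
Why: Lacey–Dieckmann cyclisation: the propionate enolate attacks the neighbouring methyl ester and expels methoxide to give the 3-methyltetronic acid without touching its quaternary carbon, while the enolised triketone and the carbinol are shielded as their anions and the reversible conditions leave C7 in the more stable trans arrangement to C8.

**Compound list**

1 | (R)-(−)-carvone | CC(=C)[C@@H]1CC=C(C)C(=O)C1 | starting material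
2 | trans-6-methylcarvone, (5R,6S)-2,6-dimethyl-5-(prop-1-en-2-yl)cyclohex-2-en-1-one | CC(=C)[C@@H]1CC=C(C)C(=O)[C@H]1C | intermediate
3 | alkynyl ketone, 6-ethynyl-6-methylcarvone (ethynyl trans to isopropenyl) | CC(=C)[C@@H]1CC=C(C)C(=O)[C@@]1(C)C#C | intermediate
4 | linear trimethylsilyl dienol ether of 3 | CC(=C)[C@@H]1C=CC(C)=C(O[Si](C)(C)C)[C@@]1(C)C#C | intermediate
5 | methyl pyruvate | CC(=O)C(=O)OC | starting material
6 | trimethylsilyl ether of aldol adduct 7 | CC(=C)[C@@H]1[C@@H]([C@](C)(O[Si](C)(C)C)C(=O)OC)C=C(C)C(=O)[C@@]1(C)C#C | intermediate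
7 | γ-aldol adduct, methyl (S)-2-hydroxypropanoate unit on C8 trans to isopropenyl | CC(=C)[C@@H]1[C@@H]([C@](C)(O)C(=O)OC)C=C(C)C(=O)[C@@]1(C)C#C | intermediate
8 | propionate ester of 7 | CC(=C)[C@@H]1[C@@H]([C@](C)(OC(=O)CC)C(=O)OC)C=C(C)C(=O)[C@@]1(C)C#C | intermediate
9 | epoxy ketone, C4–C5 oxirane anti to the C8 side chain | CC(=C)[C@@H]1[C@@H]([C@](C)(OC(=O)CC)C(=O)OC)[C@@H]2O[C@]2(C)C(=O)[C@@]1(C)C#C | intermediate
10 | secondary ozonide (1,2,4-trioxolane) from the isopropenyl group of 9 | CC3(OCOO3)[C@@H]1[C@@H]([C@](C)(OC(=O)CC)C(=O)OC)[C@@H]2O[C@]2(C)C(=O)[C@@]1(C)C#C | intermediate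
11 | methyl ketone, acetyl on C7 | CC(=O)[C@@H]1[C@@H]([C@](C)(OC(=O)CC)C(=O)OC)[C@@H]2O[C@]2(C)C(=O)[C@@]1(C)C#C | intermediate
12 | (E)-crotonaldehyde | C/C=C/C=O | starting material
13 | lithium aldolate of 11 with 12 (both carbinol epimers) | [Li+].C/C=C/C([O-])CC(=O)[C@@H]1[C@@H]([C@](C)(OC(=O)CC)C(=O)OC)[C@@H]2O[C@]2(C)C(=O)[C@@]1(C)C#C | intermediate
14 | mesylate of the aldol | C/C=C/C(OS(C)(=O)=O)CC(=O)[C@@H]1[C@@H]([C@](C)(OC(=O)CC)C(=O)OC)[C@@H]2O[C@]2(C)C(=O)[C@@]1(C)C#C | intermediate
15 | sorbyl ketone, (2E,4E)-hexa-2,4-dienoyl on C7 | C/C=C/C=C/C(=O)[C@@H]1[C@@H]([C@](C)(OC(=O)CC)C(=O)OC)[C@@H]2O[C@]2(C)C(=O)[C@@]1(C)C#C | intermediate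
16 | (E)-hex-4-enoic acid | C/C=C/CCC(=O)O | starting material
17 | (E)-hex-4-enoyl chloride | C/C=C/CCC(=O)Cl | intermediate
18 | ynone, (E)-3-oxooct-6-en-1-yn-1-yl group on C1 | C/C=C/C=C/C(=O)[C@@H]1[C@@H]([C@](C)(OC(=O)CC)C(=O)OC)[C@@H]2O[C@]2(C)C(=O)[C@@]1(C)C#CC(=O)CC/C=C/C | intermediate
19 | bicyclic vinylphosphonium alkoxide (zwitterion) | C/C=C/C=C/C(=O)[C@@H]1[C@@H]([C@](C)(OC(=O)CC)C(=O)OC)[C@H]2C(C(=O)CC/C=C/C)=C([P+](C)(C)C)[C@]1(C)C(=O)[C@@]2(C)[O-] | intermediate
20 | bicyclic enol triketone with the α-propionyloxy ester on C8 | C/C=C/C=C/C(=O)[C@@H]1[C@@H]([C@](C)(OC(=O)CC)C(=O)OC)[C@H]2C(C(=O)CC/C=C/C)=C(O)[C@]1(C)C(=O)[C@@]2(C)O | intermediate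
21 | target CNP0539719.2 | C/C=C/C=C/C(=O)[C@@H]1[C@@H]([C@]2(C)OC(=O)C(C)=C2O)[C@H]2C(C(=O)CC/C=C/C)=C(O)[C@]1(C)C(=O)[C@@]2(C)O | target

**Step count and risks**

Total step count: 12. Longest linear sequence: 11 steps (steps 1–8, 10, 11, 12).

The three steps most likely to fail:

Step 11 (Proposed new method). The phosphonio allenolate may be protonated and hydrated without closing the ring, or hydroxide may attack phosphorus instead of C2 in the release stage, so that the phosphine is lost as its oxide and C2 keeps a hydrogen. The fallback uses known chemistry and sets out from 18. The ynone is hydrated regioselectively with (Ph3P)AuNTf2 (2 mol%) and H2O in 1,4-dioxane at 40 °C to the epoxy β-diketone F1. F1 is then cyclised by intramolecular C-alkylation of its lithium diketonate at the oxirane (DBU, LiCl, CF3CH2OH, 40 °C; the hydrogen-bond-donating solvent and the chelating cation are meant to suppress closure through the enolate oxygen, the main competing pathway). This returns to the route at 20.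

Step 4. The hindered dienol ether may add sluggishly, or facial control at C8 or at the new carbinol may be poor. The fallback sets out from 4. γ-C-Acylation with methyl chlorooxoacetate (ZnBr2 cat., CH2Cl2, −78 °C) gives the α-keto ester F2. Chemoselective methyl transfer from MeTi(OiPr)3 (THF, −40 °C) to its ketone carbonyl, under Felkin–Anh control by the C8 centre, returns to the route at 7; the two carbinol epimers would have to be separated at this point.

Step 6. Facial selectivity may be poor, because the C8 side chain and the C7 isopropenyl group direct the peroxide to opposite faces. The fallback sets out from 8. Luche reduction (NaBH4, CeCl3·7H2O, MeOH, −78 °C) gives the allylic alcohol F3, with hydride expected to enter past the slim ethynyl group and anti to the C1 methyl. Hydroxyl-directed epoxidation (VO(acac)2 cat., t-BuOOH, CH2Cl2, 0 °C) delivers oxygen syn to the carbinol and gives the epoxy alcohol F4. Dess–Martin oxidation returns to the route at 9.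

**Further compounds**

F1 | step 11 | epoxy β-diketone | C/C=C/C=C/C(=O)[C@@H]1[C@@H]([C@](C)(OC(=O)CC)C(=O)OC)[C@@H]2O[C@]2(C)C(=O)[C@@]1(C)C(=O)CC(=O)CC/C=C/C
F2 | step 4 | α-keto ester | CC(=C)[C@@H]1[C@@H](C(=O)C(=O)OC)C=C(C)C(=O)[C@@]1(C)C#C
F3 | step 6 | allylic alcohol | CC(=C)[C@@H]1[C@@H]([C@](C)(OC(=O)CC)C(=O)OC)C=C(C)[C@H](O)[C@@]1(C)C#C
F4 | step 6 | epoxy alcohol | CC(=C)[C@@H]1[C@@H]([C@](C)(OC(=O)CC)C(=O)OC)[C@@H]2O[C@]2(C)[C@H](O)[C@@]1(C)C#C
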